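## Structural features

The target 22 is an (E)-enone that joins two aromatic units: a 4-hydroxyphenyl ketone (ring C) and, through the β-carbon, C5 of a 2,3-dihydrobenzofuran (benzene ring A fused to dihydrofuran ring B). Ring A carries four neighbouring substituents: O1 on C7a, the C3 methylene on C3a, a methoxy group on C4 and the enone chain on C5; C6 and C7 are unsubstituted. The only stereocentre is C2 (S), which bears a 2-hydroxypropan-2-yl group. It has no stereogenic neighbour, so nothing in the molecule can relay configuration to it, and the E double bond is the thermodynamic isomer. The fragile groups are the enone (conjugate addition, E/Z isomerisation in light), the free phenol, and the tertiary alcohol β to the aryl ether oxygen, which acid could ionise, dehydrate or ring-expand to a chroman. C2 can epimerise only while it carries a carbonyl group. The real difficulties are the absolute configuration of this isolated centre and the regiochemistry of ring A, where C5 and C7 are both activated by two oxygens. The key step exploits the fact that C3 is an unsubstituted CH2 on C3a, ortho to the C7a–O1 bond, so O1–C7a–C3a–C3 is a latent ortho-quinone methide. C2 is a single carbon that can arrive as an ylide carbon whose ester later becomes the carbinol. The 2,6-dioxygenated benzyl unit is symmetrical, so either oxygen can become O1 and the other becomes the C4 oxygen that later steers the formyl group to C5.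

## Logic of the disconnections

**22 ⇒ 19 + 20.** The Cα=Cβ bond of the enone is cut (retro-aldol condensation). It is the only bond between the two aromatic halves and has natural polarity: a methyl ketone enolate and a non-enolisable aryl aldehyde. This separates the achiral ketone 20 from the chiral aldehyde 19 and leaves the E geometry to thermodynamics. The forward step must tolerate the free phenol of 20, an electron-rich aldehyde and the tertiary alcohol.

**19 ⇒ 18 ⇒ 16.** The O–CH3 bond at C4 and then the C5–CHO bond are cut. A free hydroxyl at C4 is the one handle that distinguishes C5 (its only open ortho position) from C7, so the formyl group is introduced while the phenol is free and the methyl group afterwards. Ring A is thereby simplified to a 1,2,3-trisubstituted arene. The formylation must be strictly ortho-selective and the methylation must spare the tertiary alcohol.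

**16 ⇒ 15 ⇒ 13.** The O–Si bond is cut (protecting group) and then both C–CH3 bonds of the carbinol. The carbinol is a masked ester, and an ester is what stabilises a one-carbon ylide. The side chain at C2 shrinks to a carboxylate. The double methyl addition must outrun enolisation of 13 and of ketone 14, and the silyl ether should stay on until C2 is no longer acidic.

**13 ⇒ 4 + 9 (through 10, 11 and 12).** The C2–C3 and O1–C2 bonds are cut. C3 with C3a, C7a and O1 is the methide 10, and C2 is the ylide carbon of 11. This removes ring B and the stereocentre in one operation and gives two fragments of similar size, one of them symmetrical. The chiral sulfide must control C2, fluoride must trigger 10 without stripping everything, and 13 must not epimerise in the basic medium.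

**4 ⇒ 3 ⇒ 2 ⇒ 1.** The C–Br bond, the benzylic C–H bond (reduction) and the two O–Si bonds are cut. These are plain functional-group changes back to a commercial dihydroxy aldehyde. Silyl migration during the reduction must be avoided and 4 must be handled as a labile benzylic halide.

**9 ⇒ 7 + 8; 7 ⇒ 6 ⇒ 5.** The S–CH2 bond is cut, then both C–S bonds of the thiolane, then the O–S bonds. A sulfonium salt comes from a sulfide and an α-halo ester, and a C2-symmetric thiolane comes from a C2-symmetric diol by double displacement. This leads to two commercial compounds. Both displacements must go with clean inversion and the hindered sulfide must accept alkylation.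

## Other disconnections considered

**Alternative 1:** The cut is the C5–Cβ bond of the enone, with the future carbonyl carbon parked on the C4 oxygen. Phenol 16 would be O-alkylated with a 1-arylprop-2-ynyl unit to give aryl propargyl ether A1. On heating, A1 should rearrange (aromatic propargyl Claisen) to C5, the only open ortho carbon, and the allenyl phenol should pass by 1,5-hydrogen shift and oxa-6π closure to chromene A2. The new chromene stereocentre is of no consequence because that carbon ends as the carbonyl. From A2 the target needs hydride abstraction to the benzopyrylium ion, alkaline ring opening to the hydroxy chalcone, O-methylation of the released phenol and removal of the methoxymethyl group.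

- In its favour: the C5–C bond forms under neutral thermal conditions with no electrophilic substitution, and all three enone carbons plus ring C arrive in one operation.
- Equal to the chosen plan: regiochemical security at C5, since both rely on C5 being the single free ortho site of the C4 oxygen.
- Better than the chosen plan: it avoids an aldol condensation with a deactivated, hindered aldehyde.
- Against it: A1 is a secondary propargylic ether next to an electron-rich aryl group, so C–O heterolysis can compete with the sigmatropic shift. A2 is at the wrong oxidation level, the pyrylium/chalcone manifold is pH-dependent, and the final acidic deprotection meets the tertiary alcohol.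
- Structure: it does nothing for C2, so 16 must still be made by another asymmetric method.
- Step economy: from 16 it needs about five operations plus two for the propargylic partner, against three in the chosen plan.

**Alternative 2:** The cut is C3–C3a and O1–C2, with the C2 substituent at the alkene oxidation level. 2-Iodoresorcinol A3 and isoprene A4 would be joined with Pd(OAc)2 and a chiral phosphine. Oxidative addition of the C–I bond to zerovalent palladium, insertion of the unsubstituted vinyl group of A4 (aryl to the terminal CH2) and attack of a phenoxide on the internal terminus of the allylpalladium intermediate would give (S)-2-(prop-1-en-2-yl)-2,3-dihydrobenzofuran-4-ol A5.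

- In its favour: ring B, both ring bonds and the stereocentre come from two commercial compounds in one catalytic step.
- Equal to the chosen plan: the symmetry of A3 makes either hydroxyl a correct O1, the same device as in 4.
- Better than the chosen plan: chirality is used catalytically, and enantioselective diene heteroannulation of ortho-halophenols is a known reaction class that already reaches the 2-isopropenyl motif. The induction step of the chosen plan has no such precedent.
- Better on step economy: A5 needs a Markovnikov hydration to reach 16 and then the same three closing steps, about five steps in all against twelve (nine linear).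
- Against it: the aryl iodide is flanked by two free hydroxyl groups, which should slow oxidative addition and insertion and may bind palladium. The regiochemistry of insertion into A4 and of allyl capture (branched five-membered against six-membered ring) must both go the right way. The selectivity would have to be established for this doubly ortho-substituted substrate, the ligand is specialised, and the hydration must be done on an electron-rich free phenol.
- Mechanism: its stereo-determining step is an allylic substitution under ligand control; that of the chosen plan is an SN2 ring closure under control of the leaving group.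
- Why the chosen plan is kept: it uses stoichiometric reagents that are easy to make and has a resolution safety net at the same intermediate.

**Alternative 3:** The cut is O1–C2 together with the C–OH bond of the carbinol, and the retron is a 3-chromanol. Chromene ester A6 would be subjected to Jacobsen epoxidation and the epoxide opened reductively at the benzylic carbon to give (R)-chromanol A7. Activation of the hydroxyl of A7 should let the aryl ether oxygen shift from the gem-dimethyl carbon to the carbinol carbon with inversion, through a bridged oxonium ion that water opens at the tertiary carbon. The product is ring-contracted ester A8.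

- In its favour: the methoxy group and the C5 carbon substituent are present from the start, so no late formylation is needed, and the 1,2-shift is stereospecific.
- Better than the chosen plan: the enantioselectivity comes from a reaction with excellent precedent on 2,2-dimethylchromenes.
- Against it: the migrating oxygen is para to the ester and so a weakened neighbouring group. Elimination to the chromene, direct substitution without shift and methyl migration all compete in the cationic step. A6 needs a regioselective (angular) chromene annulation, the epoxide needs regioselective benzylic reduction, and A8 needs two redox steps to become 19.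
- Mechanism: the risk moves from asymmetric induction to a cationic skeletal rearrangement, whereas the chosen ring closure is anionic and mild.
- Step economy: roughly ten linear steps against nine, so comparable but not shorter.

Key step: step 7

## Assumptions and design remarks

- Structure check: 22 and ester 13 are both 2S, and the trans salt 9 follows from the C2-symmetric diol 5 by double inversion. The names and structures agree with one another and none needed correction.
- Design remark: the enantiomer of salt 9 is chosen to lead to the S ester 13. Either hand of the salt is made in the same way from the corresponding enantiomer of 5.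
- Design remark: one equivalent of fluoride cannot be expected to choose cleanly between the two silyl ethers of 4 and the one of 13. A small excess is therefore used, and any ester that loses its second silyl group is carried on, because it converges on 16 in steps 8 and 9.
- Design remark: the C4 hydroxyl is kept free until after formylation, because it is the only reliable control of C5 against C7.

## Route

Step 1
Reactants: 1 2,6-dihydroxybenzaldehyde
Product: 2 2,6-bis(tert-butyldimethylsilyloxy)benzaldehyde
Conditions: TBSCl (2.5 equiv), imidazole (5 equiv), DMF, 0 °C to rt
Reagents that add atoms: tert-butyldimethylsilyl chloride, CC(C)(C)[Si](C)(C)Cl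
Why: Standard O-silylation of phenols with the silyl chloride activated by imidazole; both hydroxyl groups react, which keeps the molecule symmetrical so that either oxygen can later serve as O1, and the aldehyde is untouched.

Step 2
Reactants: 2 2,6-bis(tert-butyldimethylsilyloxy)benzaldehyde
Product: 3 [2,6-bis(tert-butyldimethylsilyloxy)phenyl]methanol
Conditions: NaBH4, THF/MeOH, −10 to 0 °C, 30 min; aq. NH4Cl
Reagents that add atoms: none
Why: Borohydride reduction of the aryl aldehyde to the benzylic alcohol; low temperature and a prompt buffered quench limit transfer of a silyl group from a phenol oxygen to the new alkoxide.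

Step 3
Reactants: 3 [2,6-bis(tert-butyldimethylsilyloxy)phenyl]methanol
Product: 4 [2-(bromomethyl)-1,3-phenylene]bis(oxy)bis(tert-butyldimethylsilane)
Conditions: CBr4, PPh3, CH2Cl2, 0 °C, 20 min; pentane trituration, short silica plug, used at once
Reagents that add atoms: carbon tetrabromide, BrC(Br)(Br)Br
Why: Appel reaction: the alkoxyphosphonium ion is displaced by bromide under neutral conditions, so neither silyl ether is cleaved; the electron-rich benzylic bromide is not stored.

Step 4
Reactants: 5 hexane-2,5-diol (C2-symmetric isomer)
Product: 6 hexane-2,5-diyl dimethanesulfonate (C2-symmetric isomer)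
Conditions: MsCl, Et3N, CH2Cl2, 0 °C
Reagents that add atoms: methanesulfonyl chloride, CS(=O)(=O)Cl
Why: O-Sulfonylation of both secondary alcohols; no bond to either stereocentre is broken, so 6 keeps the configuration of 5.

Step 5
Reactants: 6 hexane-2,5-diyl dimethanesulfonate (C2-symmetric isomer)
Product: 7 trans-2,5-dimethylthiolane
Conditions: Na2S·9H2O, EtOH, rt, 24 h; distillation
Reagents that add atoms: sodium sulfide (Na2S), [Na+].[Na+].[S-2]
Why: Double SN2 displacement by sulfide, the second an intramolecular 5-exo-tet closure; each carbon is inverted once, which turns the C2-symmetric dimesylate into the trans thiolane.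

Step 6
Reactants: 7 trans-2,5-dimethylthiolane; 8 ethyl bromoacetate
Product: 9 trans-1-(2-ethoxy-2-oxoethyl)-2,5-dimethylthiolan-1-ium bromide
Conditions: neat (or acetone), rt, 3–5 d; Et2O trituration
Reagents that add atoms: none
Why: SN2 S-alkylation of the sulfide by the α-bromo ester (sulfonium salt formation); because 7 is C2-symmetric its two sulfur lone pairs are equivalent, sulfur does not become a stereocentre and a single salt should form.

Step 7
Reactants: 4 [2-(bromomethyl)-1,3-phenylene]bis(oxy)bis(tert-butyldimethylsilane); 9 trans-1-(2-ethoxy-2-oxoethyl)-2,5-dimethylthiolan-1-ium bromide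
Product: 13 ethyl (2S)-4-(tert-butyldimethylsilyloxy)-2,3-dihydro-1-benzofuran-2-carboxylate, via silyloxy ortho-quinone methide 10 (not isolated), via sulfonium ylide 11 (not isolated), via phenoxide sulfonium betaine 12 (not isolated)
Conditions: 9 (1.3 equiv; the enantiomer that gives 13), Cs2CO3 (1.5 equiv), CsF (1.3 equiv), 18-crown-6 (0.3 equiv), MeCN/CH2Cl2, −20 °C; 4 added over 2 h; −20 to 0 °C
Reagents that add atoms: none
Why: Proposed new method: the annulation belongs to the known [4+1] reaction of ortho-quinone methides with ester-stabilised sulfonium ylides, but induction by the sulfide at a methide with no substituent, where the only new stereocentre is the former ylide carbon, has no direct precedent; the closest known reactions are the chiral-sulfide and chiral-ammonium ylide annulations of substituted methides. Cs2CO3 converts 9 into ylide 11, while fluoride removes one of the two equivalent silyl groups of 4 and the phenoxide expels bromide to give methide 10, kept at low concentration by slow addition of 4. Conjugate addition of the ylide carbon to the exocyclic CH2 of 10 restores the aromatic ring and forms C2–C3 in betaine 12; direct SN2 benzylation of 11 by 4 followed by desilylation would reach the same betaine, so both entries converge. The phenoxide then displaces the thiolane at the ester-bearing carbon with inversion, a 5-exo-tet closure that forms O1–C2 and releases 7 for recovery. The carbon between ester and sulfonium in 12 is acidic, so its two epimers should interconvert through the substituted ylide faster than they close, and C2 would then be set in the ring closure under Curtin–Hammett control, the C2-symmetric thiolanium leaving group with one methyl group on each flank of the reacting carbon being the only controlling element. The step needs enantioselectivity, which rests on that leaving group and on the low temperature, and it needs 13 to keep its C2–H, which the mild heterogeneous carbonate and the much lower acidity of 13 compared with 12 should secure. Chemoselectivity between the silyl groups is eased by the symmetry of 4, and ester that loses its second silyl group is not wasted because it converges on 16 after steps 8 and 9.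

Step 8
Reactants: 13 ethyl (2S)-4-(tert-butyldimethylsilyloxy)-2,3-dihydro-1-benzofuran-2-carboxylate
Product: 15 2-[(2S)-4-(tert-butyldimethylsilyloxy)-2,3-dihydro-1-benzofuran-2-yl]propan-2-ol, via methyl ketone 14 (not isolated)
Conditions: MeMgBr (4 equiv), THF, −78 to 0 °C; aq. NH4Cl
Reagents that add atoms: methylmagnesium bromide, C[Mg]Br
Why: Double Grignard addition to the ester; ketone 14 is more electrophilic than 13 and should be consumed by the excess reagent at low temperature faster than it is enolised, so C2 keeps its configuration, and the aryl silyl ether is inert to the reagent.

Step 9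
Reactants: 15 2-[(2S)-4-(tert-butyldimethylsilyloxy)-2,3-dihydro-1-benzofuran-2-yl]propan-2-ol
Product: 16 (2S)-2-(2-hydroxypropan-2-yl)-2,3-dihydro-1-benzofuran-4-ol
Conditions: TBAF (1.2 equiv), AcOH (1.2 equiv), THF, 0 °C
Reagents that add atoms: none
Why: Fluoride cleavage of the aryl silyl ether driven by Si–F bond formation; acetic acid buffers the phenoxide, and C2 can no longer epimerise because it carries no carbonyl group.

Step 10
Reactants: 16 (2S)-2-(2-hydroxypropan-2-yl)-2,3-dihydro-1-benzofuran-4-ol
Product: 18 (2S)-4-hydroxy-2-(2-hydroxypropan-2-yl)-2,3-dihydro-1-benzofuran-5-carbaldehyde, via hydroxymethyl phenol 17 (not isolated)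
Conditions: MgCl2 (3 equiv), Et3N (5 equiv), (CH2O)n (8 equiv), MeCN, 80 °C; cold aq. citric acid
Reagents that add atoms: paraformaldehyde (as formaldehyde), C=O
Why: Magnesium-mediated ortho-formylation of a phenol (Casnati–Skattebøl reaction): the ArOMgCl species delivers coordinated formaldehyde to the only free ortho carbon, C5 (the other ortho carbon is C3a), and hydroxymethyl phenol 17 is oxidised by a second formaldehyde through hydride transfer. C7, para to the hydroxyl group, is not reached by this chelate mechanism, and the tertiary alcohol is a spectator.

Step 11
Reactants: 18 (2S)-4-hydroxy-2-(2-hydroxypropan-2-yl)-2,3-dihydro-1-benzofuran-5-carbaldehyde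
Product: 19 (2S)-2-(2-hydroxypropan-2-yl)-4-methoxy-2,3-dihydro-1-benzofuran-5-carbaldehyde
Conditions: MeI (3 equiv), K2CO3 (2 equiv), DMF, rt
Reagents that add atoms: iodomethane, CI
Why: Williamson O-methylation of the phenol; K2CO3 is too weak a base to deprotonate the tertiary alcohol, which stays free, and the aldehyde has no α-hydrogen.

Step 12
Reactants: 19 (2S)-2-(2-hydroxypropan-2-yl)-4-methoxy-2,3-dihydro-1-benzofuran-5-carbaldehyde; 20 4-hydroxyacetophenone
Product: 22 (2E)-3-[(2S)-2-(2-hydroxypropan-2-yl)-4-methoxy-2,3-dihydro-1-benzofuran-5-yl]-1-(4-hydroxyphenyl)prop-2-en-1-one, via aldol adduct 21 (not isolated)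
Conditions: KOH (10 equiv, 50% aq.), EtOH, rt, 24–48 h, dark; then cold dilute HCl to pH 5–6
Reagents that add atoms: none
Why: Claisen–Schmidt condensation: the enolate of 20 (as its phenoxide dianion) adds to the non-enolisable aldehyde 19 and aldol adduct 21 loses water by an E1cB pathway to the conjugated enone, the E isomer being the thermodynamic one. C2 has no acidic hydrogen, and the methoxy group at C4 rules out flavanone-type cyclisation.

## Compound list

1 | 2,6-dihydroxybenzaldehyde | O=Cc1c(O)cccc1O | starting material
2 | 2,6-bis(tert-butyldimethylsilyloxy)benzaldehyde | CC(C)(C)[Si](C)(C)Oc1cccc(O[Si](C)(C)C(C)(C)C)c1C=O | intermediate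
3 | [2,6-bis(tert-butyldimethylsilyloxy)phenyl]methanol | CC(C)(C)[Si](C)(C)Oc1cccc(O[Si](C)(C)C(C)(C)C)c1CO | intermediate
4 | [2-(bromomethyl)-1,3-phenylene]bis(oxy)bis(tert-butyldimethylsilane) | CC(C)(C)[Si](C)(C)Oc1cccc(O[Si](C)(C)C(C)(C)C)c1CBr | intermediate
5 | hexane-2,5-diol (C2-symmetric isomer, one enantiomer; 5–7 and the thiolane ring of 9, 11 and 12 are drawn without their hand throughout) | CC(O)CCC(C)O | starting material
6 | hexane-2,5-diyl dimethanesulfonate (C2-symmetric isomer) | CC(OS(C)(=O)=O)CCC(C)OS(C)(=O)=O | intermediate
7 | trans-2,5-dimethylthiolane | CC1CCC(C)S1 | intermediate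
8 | ethyl bromoacetate | BrCC(=O)OCC | starting material
9 | trans-1-(2-ethoxy-2-oxoethyl)-2,5-dimethylthiolan-1-ium bromide | CC1CCC(C)[S+]1CC(=O)OCC.[Br-] | intermediate
10 | 5-(tert-butyldimethylsilyloxy)-6-methylidenecyclohexa-2,4-dien-1-one | C=C1C(=O)C=CC=C1O[Si](C)(C)C(C)(C)C | intermediate
11 | ethyl 2-(trans-2,5-dimethylthiolan-1-ium-1-yl)acetate ylide (carbanion on the carbon between sulfur and ester) | CCOC(=O)[CH-][S+]1C(C)CCC1C | intermediate
12 | ethyl (2R)-3-[2-(tert-butyldimethylsilyloxy)-6-oxidophenyl]-2-(trans-2,5-dimethylthiolan-1-ium-1-yl)propanoate (the epimer that closes to 13; the two epimers at C2 interconvert) | CCOC(=O)[C@@H](Cc1c([O-])cccc1O[Si](C)(C)C(C)(C)C)[S+]1C(C)CCC1C | intermediate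
13 | ethyl (2S)-4-(tert-butyldimethylsilyloxy)-2,3-dihydro-1-benzofuran-2-carboxylate | CC(C)(C)[Si](C)(C)Oc1cccc2c1C[C@@H](C(=O)OCC)O2 | intermediate
14 | 1-[(2S)-4-(tert-butyldimethylsilyloxy)-2,3-dihydro-1-benzofuran-2-yl]ethan-1-one | CC(C)(C)[Si](C)(C)Oc1cccc2c1C[C@@H](C(C)=O)O2 | intermediate
15 | 2-[(2S)-4-(tert-butyldimethylsilyloxy)-2,3-dihydro-1-benzofuran-2-yl]propan-2-ol | CC(C)(C)[Si](C)(C)Oc1cccc2c1C[C@@H](C(C)(C)O)O2 | intermediate
16 | (2S)-2-(2-hydroxypropan-2-yl)-2,3-dihydro-1-benzofuran-4-ol | Oc1cccc2c1C[C@@H](C(C)(C)O)O2 | intermediate
17 | (2S)-5-(hydroxymethyl)-2-(2-hydroxypropan-2-yl)-2,3-dihydro-1-benzofuran-4-ol | OCc1ccc2c(c1O)C[C@@H](C(C)(C)O)O2 | intermediate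
18 | (2S)-4-hydroxy-2-(2-hydroxypropan-2-yl)-2,3-dihydro-1-benzofuran-5-carbaldehyde | O=Cc1ccc2c(c1O)C[C@@H](C(C)(C)O)O2 | intermediate
19 | (2S)-2-(2-hydroxypropan-2-yl)-4-methoxy-2,3-dihydro-1-benzofuran-5-carbaldehyde | COc1c(C=O)ccc2c1C[C@@H](C(C)(C)O)O2 | intermediate
20 | 4-hydroxyacetophenone | CC(=O)c1ccc(O)cc1 | starting material
21 | 3-hydroxy-3-[(2S)-2-(2-hydroxypropan-2-yl)-4-methoxy-2,3-dihydro-1-benzofuran-5-yl]-1-(4-hydroxyphenyl)propan-1-one (both epimers at the carbinol carbon) | COc1c(C(O)CC(=O)c2ccc(O)cc2)ccc2c1C[C@@H](C(C)(C)O)O2 | intermediate
22 | (2E)-3-[(2S)-2-(2-hydroxypropan-2-yl)-4-methoxy-2,3-dihydro-1-benzofuran-5-yl]-1-(4-hydroxyphenyl)prop-2-en-1-one | COc1c(/C=C/C(=O)c2ccc(O)cc2)ccc2c1C[C@@H](C(C)(C)O)O2 | target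

## Step count and least certain steps

Total: 12 steps. Longest linear sequence: 9 steps (steps 1–3 and 7–12 from 1; the sulfonium branch, steps 4–6 and 7–12 from 5, is equally long).

**Step 7 (key step, proposed new method).** The most likely failure is weak discrimination between the two diastereomeric ring-closing transition states, because the methyl groups of the leaving thiolane are two bonds from the reacting carbon; this would erode the enantiomeric purity. Lesser risks are β-elimination of the sulfide from the betaine, oligomerisation of the methide, and base-mediated epimerisation of the product ester. Fallback by known chemistry, setting out from 4: the same fluoride-triggered annulation is run with the achiral, commercial (2-ethoxy-2-oxoethyl)dimethylsulfonium bromide and Cs2CO3, an annulation of established type. It gives racemic ethyl 4-(tert-butyldimethylsilyloxy)-2,3-dihydro-1-benzofuran-2-carboxylate F1, which is resolved by preparative chromatography on a chiral stationary phase. The S enantiomer is 13, where the route is rejoined, and the unwanted half of F1 can be racemised with an amine base and recycled.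

**Step 3.** The bromide lies next to two oxygen-bearing ring positions, so ionisation on silica or on standing, followed by silyl loss and uncontrolled methide formation and oligomerisation, is the likely failure. Fallback setting out from 3: acetylation (Ac2O, pyridine, DMAP) gives [2,6-bis(tert-butyldimethylsilyloxy)phenyl]methyl acetate F2, a benzylic ester that can be purified and stored. Under the fluoride conditions of step 7 the phenoxide expels acetate and the route is rejoined at 10.

**Step 6.** The sulfide is branched at both α-carbons, so slow or reversible S-alkylation and dealkylation of the salt by bromide on concentration are the likely failures. Fallback setting out from 7: Rh2(OAc)4-catalysed decomposition of ethyl diazoacetate in the presence of 7 transfers the carbene to sulfur, a known way to ester-stabilised sulfonium ylides. It gives the ylide without passing through a salt, and the route is rejoined at 11 in step 7.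

**Step 10.** Incomplete formylation is the likely failure, because the tertiary alkoxide and O1 compete for magnesium; condensation of the hydroxymethyl intermediate with a second phenol to diarylmethanes is also possible. Fallback setting out from 16: amine-directed ortho-bromination (NBS, catalytic iPr2NH, CH2Cl2) gives (2S)-5-bromo-2-(2-hydroxypropan-2-yl)-2,3-dihydro-1-benzofuran-4-ol F3. O-Methylation (MeI, K2CO3) gives 2-[(2S)-5-bromo-4-methoxy-2,3-dihydro-1-benzofuran-2-yl]propan-2-ol F4. Bromine–lithium exchange (n-BuLi, 2.2 equiv, THF, −78 °C) and quenching with DMF rejoin the route at 19.

**Step 12.** Slow condensation is the likely failure: the phenoxide of 20 lowers the acidity of its methyl group, and the aldehyde is deactivated by two alkoxy donors and flanked by the methoxy group. Long exposure to strong base then invites Cannizzaro disproportionation. Fallback setting out from 20 and 19: 20 is protected with 3,4-dihydro-2H-pyran (PPTS, CH2Cl2) as 1-[4-(oxan-2-yloxy)phenyl]ethan-1-one F5. Condensation of F5 with 19 (KOH, EtOH, or Ba(OH)2, MeOH) gives (2E)-3-[(2S)-2-(2-hydroxypropan-2-yl)-4-methoxy-2,3-dihydro-1-benzofuran-5-yl]-1-[4-(oxan-2-yloxy)phenyl]prop-2-en-1-one F6. Mild acetal exchange (PPTS, MeOH, 40 °C) frees the phenol and rejoins the route at 22.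

## Further compounds

F1 | step 7 | racemic ethyl 4-(tert-butyldimethylsilyloxy)-2,3-dihydro-1-benzofuran-2-carboxylate | CCOC(=O)C1Cc2c(O[Si](C)(C)C(C)(C)C)cccc2O1
F2 | step 3 | [2,6-bis(tert-butyldimethylsilyloxy)phenyl]methyl acetate | CC(=O)OCc1c(O[Si](C)(C)C(C)(C)C)cccc1O[Si](C)(C)C(C)(C)C
F0 | step 6 | none | none
F3 | step 10 | (2S)-5-bromo-2-(2-hydroxypropan-2-yl)-2,3-dihydro-1-benzofuran-4-ol | Oc1c(Br)ccc2c1C[C@@H](C(C)(C)O)O2
F4 | step 10 | 2-[(2S)-5-bromo-4-methoxy-2,3-dihydro-1-benzofuran-2-yl]propan-2-ol | COc1c(Br)ccc2c1C[C@@H](C(C)(C)O)O2
F5 | step 12 | 1-[4-(oxan-2-yloxy)phenyl]ethan-1-one (racemic at the acetal carbon) | CC(=O)c1ccc(OC2CCCCO2)cc1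
F6 | step 12 | (2E)-3-[(2S)-2-(2-hydroxypropan-2-yl)-4-methoxy-2,3-dihydro-1-benzofuran-5-yl]-1-[4-(oxan-2-yloxy)phenyl]prop-2-en-1-one (both epimers at the acetal carbon) | COc1c(/C=C/C(=O)c2ccc(OC3CCCCO3)cc2)ccc2c1C[C@@H](C(C)(C)O)O2
A1 | alternative 1 | 2-[(2S)-4-({1-[4-(methoxymethoxy)phenyl]prop-2-yn-1-yl}oxy)-2,3-dihydro-1-benzofuran-2-yl]propan-2-ol (both epimers at the propargylic carbon) | C#CC(Oc1cccc2c1C[C@@H](C(C)(C)O)O2)c1ccc(OCOC)cc1
A2 | alternative 1 | (8S)-8-(2-hydroxypropan-2-yl)-2-[4-(methoxymethoxy)phenyl]-8,9-dihydro-2H-furo[2,3-h]chromene (both epimers at the chromene C2) | COCOc1ccc(cc1)C1C=Cc2ccc3c(c2O1)C[C@@H](C(C)(C)O)O3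
A3 | alternative 2 | 2-iodobenzene-1,3-diol (2-iodoresorcinol) | Oc1cccc(O)c1I
A4 | alternative 2 | 2-methylbuta-1,3-diene (isoprene) | C=CC(C)=C
A5 | alternative 2 | (2S)-2-(prop-1-en-2-yl)-2,3-dihydro-1-benzofuran-4-ol | Oc1cccc2c1C[C@@H](C(C)=C)O2
A6 | alternative 3 | methyl 5-methoxy-2,2-dimethyl-2H-chromene-6-carboxylate | COC(=O)c1ccc2OC(C)(C)C=Cc2c1OC
A7 | alternative 3 | methyl (3R)-3-hydroxy-5-methoxy-2,2-dimethyl-3,4-dihydro-2H-chromene-6-carboxylate | COC(=O)c1ccc2OC(C)(C)[C@H](O)Cc2c1OC
A8 | alternative 3 | methyl (2S)-2-(2-hydroxypropan-2-yl)-4-methoxy-2,3-dihydro-1-benzofuran-5-carboxylate | COC(=O)c1ccc2c(c1OC)C[C@@H](C(C)(C)O)O2
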